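The readings stem from a simulated flask for an exercise.

I counted halvings. Free catalyst turns starting material and reagent into target. The grey run is the very flask asked about, followed to 5.00 h, and the teal run was made earlier, hotter and with less capture agent.

in all of them: starting material 0.52 M; reagent 0.546 M

|  | second substrate | capture agent | free catalyst | temperature | remark | time |
|---|---|---|---|---|---|---|
| grey | 0.26 M | 0.052 M | 3 mM | 35 °C | the very flask that is asked about, followed so far |  |
| teal | 0.26 M | 0.035 M | 3 mM | 41 °C | run made earlier |  |
| flask | 0.260 M | 0.0520 M | 3.0 mM | 35 °C |  | 8.0 h |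

| run | time / h | target / % | starting material / % |
|---|---|---|---|
| grey | 0.333 | 15.6 | 82.7 |
| grey | 1.00 | 35.6 | 64.7 |
| grey | 1.50 | 43.3 | 56.1 |
| grey | 2.50 | 51.2 | 48.4 |
| grey | 4.00 | 56.0 | 43.8 |
| grey | 5.00 | 56.5 | 43.3 |
| teal | 0.333 | 22.0 | 77.3 |
| teal | 0.500 | 29.3 | 70.8 |
| teal | 0.833 | 38.7 | 60.3 |
| teal | 1.33 | 48.1 | 52.0 |
| teal | 2.50 | 55.5 | 44.2 |
| teal | 4.00 | 57.9 | 41.8 |

(readings scatter by 0.3 percentage points)

- target that was removed still counts
- the numbers in the tables scatter with a standard deviation of 0.3 percentage points
- additions bring no volume worth counting

- east: at 8.0 h take out 90% of the target then present, then wait 8.0 h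
- north-west: at 8.0 h add reagent, 100% of the amount charged, then wait 8.0 h
- south-east: at 8.0 h add free catalyst, 100% of the amount charged, then wait 8.0 h
- west: change nothing and wait 8.0 h more
- south-west: at 8.0 h raise the temperature by 10 K, then wait 8.0 h

* target, in percent of the starting material first charged, at 8.0 h
* the remedy with the largest gain of target, or "none" below 2 percentage points (east / north-west / south-east / west / south-west / none)
* target present, with what was taken out counted in, in percent of the starting material first charged, after north-west
* target present, with what was taken out counted in, in percent of the starting material first charged, after south-west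

From the grey readings at 1.00 h and 2.50 h I got 0.758 h. This is the stopping half-life, the time in which the gap between target and its last reading halves, and I ranked the flasks by it.

The shortest rung was teal, whose gap halved in 0.559 h, yet it reached 57.9% against 56.5% in grey, so I expected little from heat, though the two runs differ in capture agent as well. Next came grey's own 0.758 h. The readings then spanned 6.60 halvings, and the last step in target was 0.5 percentage points. Allowing one more such step, I reckoned 57.0% at 8.0 h, which is 10.6 halvings in.

Grey had stopped with 43.3% of its starting material left and, counting by target, 46.2% of its reagent, so neither partner had run out. Capture agent outnumbered the catalyst 17.3 to one, so I judged that the catalyst was being lost, and that stayed a judgement. On that reading, reagent, heat and removal of target would leave about 57.0%. I took a fresh charge of free catalyst to restart the clock. If the rate follows both partners, it would gain 11 points, so I chose south-east.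

The forecast also stood at 57% but chose north-west, with 73.5% after north-west and 60% after south-west, on “a reversible reaction”.

The flask gave 57.7%, and the best remedy was south-east, gaining 18 points, with 57.9% after north-west and 57.7% after south-west.

    reagent + catalyst intermediate A → spent catalyst (k = 0.00996 M⁻¹ min⁻¹, Ea = 66.0 kJ mol⁻¹)
    second substrate + free catalyst ⇌ catalyst intermediate B (K = 21.8 M⁻¹, k = 1.82 M⁻¹ min⁻¹, Ea = 68.0 kJ mol⁻¹, ΔH = −34.0 kJ mol⁻¹)
    reagent + catalyst intermediate B → free catalyst + second product (k = 2.08 M⁻¹ min⁻¹, Ea = 44.0 kJ mol⁻¹)
    reagent + catalyst intermediate A → free catalyst + target (k = 4.21 M⁻¹ min⁻¹, Ea = 55.0 kJ mol⁻¹)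
    starting material + free catalyst ⇌ catalyst intermediate A (K = 48.6 M⁻¹, k = 21.2 M⁻¹ min⁻¹, Ea = 55.0 kJ mol⁻¹, ΔH = −53.0 kJ mol⁻¹)
    catalyst intermediate B + capture agent → trapped intermediate (k = 1.64 M⁻¹ min⁻¹, Ea = 69.0 kJ mol⁻¹)
    (constants at 35 °C)

At 8.00 h the flask held 0.317% of its catalyst in working forms, against 76.0% as trapped intermediate and 23.7% as spent catalyst, both off-cycle. Waiting 8.0 h more meant 10.6 further halvings, and west gained 0.091 points. A neighbouring flask with 0.013 M of capture agent kept 9.39% in working forms at 8.00 h, which counted as steady loss is a halving of working catalyst every 2.34 h, against 0.964 h in the flask, and its target stood at 78.9%.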